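The route rests on the bond between the furan α-carbon (C2 of the 2,4-disubstituted furan) and C1 of the 2,5-dihydroxyphenyl ring. Because the two phenolic oxygens are para, this ring is the reduced form of 1,4-benzoquinone, whose four CH carbons are equivalent acceptor sites, so the quinone serves as an umpoled hydroquinone. In the key step the free α-C–H (C5) of a 3-substituted furan that already carries the complete (R)-acyloxy side chain adds to benzoquinone, and tautomerisation re-aromatises the six-membered ring: the unprotected target should form directly from two unfunctionalised partners. The furan comes from 3-furaldehyde by Brown allylation, cross-metathesis and acylation.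

Key step: step 4

Remark: the carbinol carbon of the target is (R) (O > furyl C > CH2 > H). The 3-furyl group is assumed to behave like phenyl in the facial models of the allylboration and of the oxazaborolidine reduction used in a fallback.

Step 1
Reactants: 1 furan-3-carbaldehyde
Product: 3 (R)-1-(furan-3-yl)but-3-en-1-ol, via borinate ester 2 (not isolated)
Conditions: (+)-Ipc2BOMe, allylMgBr, Et2O, 0 °C → rt; then 1, −78 °C; then 3 M NaOH, 30% H2O2, rt
Reagents that add atoms: allylmagnesium bromide, C=CC[Mg]Br (allyl group of 2 and 3, passed on through the B-allyl borane); (+)-B-methoxydiisopinocampheylborane, COB([C@H]1C[C@H]2C[C@@H]([C@@H]1C)C2(C)C)[C@H]1C[C@H]2C[C@@H]([C@@H]1C)C2(C)C (its Ipc2B unit is held only in intermediate 2)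
Why: Brown asymmetric allylboration: the B-allyl reagent derived from (−)-α-pinene should transfer allyl through a closed chair (Zimmerman–Traxler) transition state to the Re face of the aldehyde, as it does with benzaldehyde, which sets the (R) carbinol centre under reagent control; oxidative cleavage of the borinate releases the alcohol.

Step 2
Reactants: 3 (R)-1-(furan-3-yl)but-3-en-1-ol
Product: 4 (R)-1-(furan-3-yl)-4-methylpent-3-en-1-ol
Conditions: 2-methyl-2-butene (large excess, co-solvent), Grubbs II (3 mol %), CH2Cl2, 40 °C, sealed tube
Reagents that add atoms: 2-methyl-2-butene, CC=C(C)C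
Why: Olefin cross-metathesis of a terminal alkene with excess 2-methyl-2-butene should exchange =CH2 for =CMe2 with loss of propene; the furan and the free hydroxyl are tolerated by the Ru carbene and the carbinol centre is not involved.

Step 3
Reactants: 4 (R)-1-(furan-3-yl)-4-methylpent-3-en-1-ol
Product: 5 (R)-1-(furan-3-yl)-4-methylpent-3-en-1-yl 3-methylbutanoate
Conditions: isovaleryl chloride, Et3N, DMAP (cat.), CH2Cl2, 0 °C → rt
Reagents that add atoms: 3-methylbutanoyl chloride (isovaleryl chloride), CC(C)CC(=O)Cl
Why: DMAP-catalysed O-acylation of a secondary alcohol; the C–O bond at the stereocentre is not broken, so the (R) configuration is retained.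

Step 4
Reactants: 5 (R)-1-(furan-3-yl)-4-methylpent-3-en-1-yl 3-methylbutanoate; 6 1,4-benzoquinone
Product: 8 (R)-1-[5-(2,5-dihydroxyphenyl)furan-3-yl]-4-methylpent-3-en-1-yl 3-methylbutanoate (target), via dienone tautomer 7 (not isolated)
Conditions: 6 (0.95 equiv, slow addition), Sc(OTf)3 (5 mol %), MeCN, −20 → 0 °C, Ar, dark; work-up and chromatography under Ar
Reagents that add atoms: none
Why: The Lewis acid binds a quinone carbonyl, the free α-carbon C5 of the furan attacks a quinone CH carbon in a Friedel–Crafts/Michael sense, proton loss re-aromatises the furan to dienone 7, and enolisation of 7 aromatises the six-membered ring, so the net change is a redox-neutral C–H/C–H union in which every atom of both partners ends up in the product. The closest known reaction type is the acid-catalysed conjugate addition of alkylfurans, pyrroles and indoles to p-quinones, which gives (hetero)aryl hydroquinones. No ring is closed and no stereocentre is created in the product, since the sp3 carbon of 7 is erased on enolisation and the carbinol centre lies outside the reacting π-systems. The step needs attack at C5 and not at C2 of the furan: only the α-positions are reactive, C2 is flanked by the branched secondary carbon and is deactivated by the σ-withdrawing acyloxy group, while the four CH positions of 6 are equivalent, so the quinone side poses no regiochemical question. It also needs the furan to react ahead of the trisubstituted alkene and to add only once, which the higher π-nucleophilicity of the furan and the loss of acceptor character in the hydroquinone product should secure. Slow addition of slightly substoichiometric 6 under argon at low temperature is meant to keep the product from being oxidised onward and to spare the furylic ester.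

Compound list
1 | furan-3-carbaldehyde (3-furaldehyde) | O=Cc1ccoc1 | starting material
2 | (R)-1-(furan-3-yl)but-3-en-1-yl diisopinocampheylborinate (borinate ester) | C=CC[C@@H](OB([C@H]1C[C@H]2C[C@@H]([C@@H]1C)C2(C)C)[C@H]1C[C@H]2C[C@@H]([C@@H]1C)C2(C)C)c1ccoc1 | intermediate
3 | (R)-1-(furan-3-yl)but-3-en-1-ol | C=CC[C@@H](O)c1ccoc1 | intermediate
4 | (R)-1-(furan-3-yl)-4-methylpent-3-en-1-ol | CC(C)=CC[C@@H](O)c1ccoc1 | intermediate
5 | (R)-1-(furan-3-yl)-4-methylpent-3-en-1-yl 3-methylbutanoate | CC(C)=CC[C@@H](OC(=O)CC(C)C)c1ccoc1 | intermediate
6 | 1,4-benzoquinone | O=C1C=CC(=O)C=C1 | starting material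
7 | (1R)-1-[5-(3-hydroxy-6-oxocyclohexa-2,4-dien-1-yl)furan-3-yl]-4-methylpent-3-en-1-yl 3-methylbutanoate (dienone tautomer, ring sp3 centre undefined) | CC(C)=CC[C@@H](OC(=O)CC(C)C)c1coc(C2C=C(O)C=CC2=O)c1 | intermediate
8 | (R)-1-[5-(2,5-dihydroxyphenyl)furan-3-yl]-4-methylpent-3-en-1-yl 3-methylbutanoate | CC(C)=CC[C@@H](OC(=O)CC(C)C)c1coc(-c2cc(O)ccc2O)c1 | target

Total step count: 4
Longest linear sequence: 4 steps (1 → 3 → 4 → 5 → 8)

Steps most likely to fail

Step 4. Three things may go wrong: attack at the hindered α-position next to the side chain may compete with attack at C5, the electron-rich product may be oxidised onward by unreacted quinone, and the Lewis acid may ionise the furylic ester with loss of configuration. The fallback sets out from 5 and comes back at 8, and it makes the same furan–aryl bond under base instead of acid. Iridium-catalysed C–H borylation of 5 ([Ir(OMe)(cod)]2, dtbpy, B2pin2, hexane, rt) is governed by sterics and should go to the α-position remote from the branched side chain, giving (R)-4-methyl-1-[5-(4,4,5,5-tetramethyl-1,3,2-dioxaborolan-2-yl)furan-3-yl]pent-3-en-1-yl 3-methylbutanoate F1. Suzuki–Miyaura coupling of F1 with commercial 2-bromobenzene-1,4-diol (Oc1ccc(O)c(Br)c1) with a fast precatalyst (XPhos Pd G3, degassed aqueous K3PO4, THF, rt to 40 °C), chosen to outrun protodeboronation of the 2-furyl boronate, should then give 8 with the regiochemistry fixed by the two coupling handles.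

Step 2. The free carbinol or the furan may deactivate the catalyst, the alkene exchange may stop at the ethylidene (crotyl) stage, or the double bond may migrate. The fallback sets out from 3 and comes back at 4, and it builds the isopropylidene unit by carbonyl olefination instead of metathesis. Silylation of 3 (TBSCl, imidazole, DMF) gives (R)-tert-butyl{[1-(furan-3-yl)but-3-en-1-yl]oxy}dimethylsilane F2. Lemieux–Johnson cleavage of the terminal alkene (OsO4 cat., NaIO4, 2,6-lutidine, dioxane–water), which should leave the aromatic furan alone, gives (R)-3-[(tert-butyldimethylsilyl)oxy]-3-(furan-3-yl)propanal F3. Wittig olefination with isopropylidenetriphenylphosphorane (isopropyltriphenylphosphonium iodide, n-BuLi, THF, −78 → 0 °C) gives (R)-tert-butyl{[1-(furan-3-yl)-4-methylpent-3-en-1-yl]oxy}dimethylsilane F4, and TBAF in THF returns 4.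

Step 1. Facial selectivity may be insufficient, and the small carbinol may be hard to separate from the terpene alcohol left by the chiral reagent. The fallback sets out from 1 and comes back at 3, and it sets the centre by catalytic asymmetric reduction of a ketone instead of reagent-controlled C–C bond formation. Addition of allylmagnesium bromide to 1 (THF, −78 °C) gives rac-1-(furan-3-yl)but-3-en-1-ol F5. Buffered Dess–Martin oxidation (DMP, NaHCO3, CH2Cl2, 0 °C) gives the β,γ-unsaturated ketone 1-(furan-3-yl)but-3-en-1-one F6, which is used at once to avoid conjugation of the alkene. Corey–Bakshi–Shibata reduction ((S)-Me-CBS cat., catecholborane, toluene, −78 °C), with the furyl ring as the large group, should deliver (R)-3 in the sense in which aryl alkyl ketones give (R)-carbinols, and catecholborane should leave the terminal alkene untouched.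

Further compounds
F1 | step 4 | (R)-4-methyl-1-[5-(4,4,5,5-tetramethyl-1,3,2-dioxaborolan-2-yl)furan-3-yl]pent-3-en-1-yl 3-methylbutanoate | CC(C)=CC[C@@H](OC(=O)CC(C)C)c1coc(B2OC(C)(C)C(C)(C)O2)c1
F2 | step 2 | (R)-tert-butyl{[1-(furan-3-yl)but-3-en-1-yl]oxy}dimethylsilane | C=CC[C@@H](O[Si](C)(C)C(C)(C)C)c1ccoc1
F3 | step 2 | (R)-3-[(tert-butyldimethylsilyl)oxy]-3-(furan-3-yl)propanal | O=CC[C@@H](O[Si](C)(C)C(C)(C)C)c1ccoc1
F4 | step 2 | (R)-tert-butyl{[1-(furan-3-yl)-4-methylpent-3-en-1-yl]oxy}dimethylsilane | CC(C)=CC[C@@H](O[Si](C)(C)C(C)(C)C)c1ccoc1
F5 | step 1 | rac-1-(furan-3-yl)but-3-en-1-ol | C=CCC(O)c1ccoc1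
F6 | step 1 | 1-(furan-3-yl)but-3-en-1-one | C=CCC(=O)c1ccoc1
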